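## Analysis of the target

The target 27 has five rings. Ring A, a 4-hydroxy-3-methoxyphenyl group, sits on C2 of a 2,3-dihydrobenzofuran (dihydrofuran ring B: O1, C2, C3, C3a, C7a; benzene ring C: C3a to C7a). Ring C carries a methoxy group at C7 and, at C5, the C2′ atom of a benzofuran (furan ring D, benzene ring E) with a methoxy group at C7′ and a 3-hydroxypropyl chain at C5′. The two stereocentres, C2 (S) and C3 (R), are adjacent, and the aryl group at C2 and the hydroxymethyl group at C3 lie on opposite faces of ring B (trans). C2 is a benzylic ether carbon para to a free phenol, so acid or strong base can open the C2–O1 bond through a para-quinone methide; this endangers the configuration at C2 and, with a free CH2OH at C3, can end in loss of formaldehyde. The benzofuran is electron-rich and sensitive to electrophiles and strong acid, and the phenol and both primary alcohols must be free at the end. The difficulty is to secure the absolute configuration of the C2/C3 pair at a centre that ionises easily, and to assemble the 1,2,3,5-tetrasubstituted ring C with two different oxygen substituents and a biaryl bond in the right pattern. The strategy rests on ring C itself: C7a (bearing O1) and C3a (bearing C3) are tied together by the three-atom unit O1–C2–C3, C7 carries OMe and C5 the benzofuranyl group. That is the benzene ring left when a 3-alkoxy-4-methoxy-6-arylpyridazine adds an alkyne, held on the alkoxy oxygen by a two-carbon chain, across its C3 and C6 and then loses its two nitrogen atoms.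

## Retrosynthetic reasoning

**Protecting groups.** 27 is taken back to the fully protected pentacycle 25 through the phenol 26. In 25 the ring A oxygen is a tosylate and the two primary alcohols are silyl ethers (tert-butyldimethylsilyl on the propyl chain, triisopropylsilyl on the C3 hydroxymethyl group). No skeletal bond is cut; the gain is that the sulfonate keeps ring A electron-poor through every step in which the benzylic C2–O bond could ionise, and a tosylate has no α-hydrogen through which an alkoxide base could fragment it. In the forward direction the sulfonate is cleaved first, while the C3 side chain is still silylated and cannot be lost by retro-aldol-type fragmentation, and the silyl ethers are removed last under buffered conditions.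

**Ring C and ring B (key disconnection).** In 25 the bonds C3a–C7a and C4–C5 are cut and an N=N unit is put back between C7a and C5. This gives the pyridazinyl ether 23: pyridazine C3 carries the ether oxygen, C4 the methoxy group, C6 the benzofuranyl group, and a terminal alkyne hangs from the carbon that becomes C3. The cut is made here and not at C2–C3 or O1–C2 because it removes ring C and ring B together while leaving both stereocentres in an open chain, where they can be set by acyclic stereocontrol and are untouched when the rings form. The forward reaction must make the alkyne add across pyridazine C3 and C6 (adduct 24) faster than the benzylic ether decomposes; aromatisation by loss of the diazo bridge is then irreversible, and the tether allows only one regiochemistry.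

**Aryl ether bond.** 23 is cut between pyridazine C3 and the ether oxygen into the chloropyridazine 12 and the homopropargylic alcohol 21, which reacts as its alkoxide 22. Cutting on the heteroaryl side of the oxygen means that the carbinol C–O bond is never broken, so C2 keeps its configuration, and the two halves of the molecule meet one step before the key step. The forward reaction is a nucleophilic aromatic substitution at the only carbon of 12 that carries a leaving group. The triisopropylsilyl ether was chosen for this step: the alkoxide in 22 stands in a 1,3-relation to the silyl ether, and a smaller silyl group could migrate to it.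

**The C2–C3 bond and both stereocentres.** 21 is cut between the carbinol carbon and the propargylic carbon into the aldehyde 19 and the allenylzinc reagent 20, which is made in the flask from the propargylic mesylate 17. This is the place where one purchasable stereocentre can be turned into both stereocentres of the target: 20 carries the chirality of 17 as axial chirality and returns it as the configuration of C3, and the cyclic transition state places the carbinol anti to it. The forward reaction must transfer chirality without loss and must prefer the anti mode with an aromatic aldehyde.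

**The propargylic mesylate.** 17 comes from alcohol 16 by sulfonylation, 16 from diol 15 by silylation of the primary hydroxyl group, 15 from the dioxolane 14 by acetal hydrolysis, and 14 from the chiral-pool aldehyde 13 by one-carbon homologation to the alkyne. The stereocentre of 13 is unchanged in space throughout (its descriptor changes from R to S only because the aldehyde becomes an alkyne), so the absolute configuration of 27 traces to 13.

**Ring A.** 19 is the tosylate of vanillin 18.

**Biaryl bond.** 12 is cut between pyridazine C6 and benzofuran C2 into the dichloropyridazine 9 and the benzofuran 7, which is metalated at C2 (lithium compound 10, then zinc compound 11). This coupling is placed before the ether formation because the chloride of 9 remote from the methoxy group should be the more reactive one; using it for the carbon–carbon bond leaves the chloride next to the methoxy group, which is the one the ether needs. 9 comes from 8 by substitution of its most reactive chloride, the one at C4.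

**Ring D.** The furan ring of 7 is cut at O1′–C2′ and C3′–C3a′. 7 is the silyl ether of alcohol 6, and 6 arises from the iodophenol 2 and the two-carbon alkyne 3 by cross-coupling (4), C-desilylation (5) and closure of the phenol oxygen onto the alkyne. 2 is made by iodinating 1 ortho to its hydroxyl group, so the three substituents of ring E are already in place in the starting material.

## Alternatives that were turned down

**Alternative 1: (4+1) annulation of an ortho-quinone methide with a chiral sulfur ylide.**
- **Disconnection:** O1–C2 and C2–C3 are cut, so that C2 with ring A arrives as a one-carbon unit.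
- **Forward key step:** Cs2CO3 acts on the phenol sulfone A1 and on the benzylic sulfonium salt A2 (from a C2-symmetric trans-thiolane, whichever enantiomer of the sulfide leads to the (2S,3R) product). Loss of sulfinate from A1 unmasks the quinone methide and deprotonation of A2 gives the ylide. Conjugate addition forms C2–C3, and the phenoxide then displaces the sulfide to close ring B, giving the 5-bromo compound A3.
- **For it:** room-temperature conditions, inherent trans selectivity from the anti-periplanar ring closure, a convergent union of two simple aromatic pieces, and a bromide at C5 ready for coupling with zinc reagent 11.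
- **Against it for this target:** the absolute configuration depends on face discrimination by the sulfide in a bimolecular addition to a quinone methide that bears a CH2OSi group on its methide carbon, and that intermediate can also tautomerise to a vinylphenol. A stoichiometric chiral sulfide is needed. After A3 there remain a cross-coupling, a debenzylation that must spare the benzofuran and the benzylic C2–O1 bond, and a desilylation.
- **Comparison:** on mildness and convergence this alternative is as strong as or stronger than the chosen route, and its step count is similar. The pyridazine route offers instead a configuration derived stereospecifically from a chiral-pool centre before any ring is closed, and a ring closure that has no stereochemical decision to make.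

**Alternative 2: rhodium carbene C–H insertion.**
- **Disconnection:** only C2–C3 is cut; ring B is closed by inserting a carbene at C3 into a benzylic C–H bond of a ring A benzyl ether on O1.
- **Forward key step:** Rh2(S-DOSP)4 decomposes the aryldiazoacetate A4, and the carbene inserts into the O–CH2 group to give the ester A5.
- **For it:** the stereocentres are made by a catalytic enantioselective step, A4 is reached quickly by O-benzylation and diazo transfer, and insertion next to an ether oxygen is a favourable case.
- **Against it for this target:** such insertions tend to give the cis-2,3-disubstituted ring kinetically, so an epimerisation at C3 (α to the ester) would probably be needed to reach trans. The methoxy group flanking the ether oxygen makes the level of enantiocontrol uncertain. C3 arrives as an ester that must be reduced, and the coupling at C5 and the debenzylation remain as in alternative 1.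
- **Comparison:** it is stronger on catalytic asymmetric induction and on the length of the path to the bicyclic core. The chosen route offers C3 at the right oxidation level from the start, a trans relation fixed in the acyclic precursor and not by a later epimerisation, and an absolute configuration that does not depend on a catalyst–substrate match.

**Alternative 3: acylation–intramolecular Wittig closure of the benzofuran.**
- **Disconnection:** ring D is cut at O1′–C2′ and C2′=C3′, so that the dihydrobenzofuran arrives as the C5 acid chloride A6 and ring E as the (2-hydroxybenzyl)phosphonium salt A7.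
- **Forward key step:** A6 acylates the phenol of A7, Et3N generates the ylide, and intramolecular Wittig olefination of the new ester carbonyl closes the furan ring to give the triacetate A8, which one mild methanolysis would convert into 27.
- **For it:** a dependable, metal-free benzofuran synthesis, a late convergent union, and a single final deprotection; on the end game it is stronger than the chosen route, which needs two steps.
- **Against it for this target:** the real difficulty, the (2S,3R) dihydrobenzofuran, is left unsolved, because A6 must first be made by some other enantioselective method and then taken through acid chloride formation next to a benzylic ether. Acyl transfer from the aryl acetate of A6 to the phenol of A7 is conceivable under the basic conditions, and A7 needs its own sequence from 1.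
- **Comparison:** it is excellent for ring D, but overall longer once the stereocentres are paid for. The chosen route builds ring D in two steps from 1 and spends its key step on rings B and C, where the stereochemical and substitution-pattern problems lie.

Key step: step 13

Assumption: 13 is used as purchased (R)-2,3-O-isopropylideneglyceraldehyde of high enantiomeric purity, freshly distilled; its stereocentre is the only source of absolute configuration in the route.

## Route

Step 1
Reactants: 1 4-(3-hydroxypropyl)-2-methoxyphenol (dihydroconiferyl alcohol)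
Product: 2 4-(3-hydroxypropyl)-2-iodo-6-methoxyphenol
Conditions: I2, NaHCO3, THF–H2O, 0 °C → rt
Reagents that add atoms: iodine (I2), [I][I]
Why: Electrophilic aromatic iodination of the phenoxide; the para position is occupied by the side chain, so iodine should enter the one free position ortho to the hydroxyl group, which the phenoxide activates more strongly than the methoxy group activates its own ortho and para positions.

Step 2
Reactants: 2 4-(3-hydroxypropyl)-2-iodo-6-methoxyphenol; 3 ethynyltrimethylsilane
Product: 6 3-(7-methoxy-1-benzofuran-5-yl)propan-1-ol, via silylethynylphenol 4 (not isolated), via ethynylphenol 5 (not isolated)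
Conditions: PdCl2(PPh3)2 (cat.), CuI (cat.), Et3N, THF, rt; then TBAF, 65 °C
Reagents that add atoms: none
Why: Sonogashira coupling of the aryl iodide with 3 gives 4; fluoride then removes the C-silyl group, and the phenoxide of 5 adds 5-endo-dig to the terminal alkyne, helped by the copper and palladium salts still present, to give the benzofuran with C2 unsubstituted.

Step 3
Reactants: 6 3-(7-methoxy-1-benzofuran-5-yl)propan-1-ol
Product: 7 tert-butyl[3-(7-methoxy-1-benzofuran-5-yl)propoxy]dimethylsilane
Conditions: TBSCl, imidazole, DMF, rt
Reagents that add atoms: tert-butylchlorodimethylsilane (TBSCl), CC(C)(C)[Si](C)(C)Cl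
Why: Standard silylation of a primary alcohol; the silyl ether shields the side chain from the organolithium of step 5 and from NaH in step 12.

Step 4
Reactants: 8 3,4,6-trichloropyridazine
Product: 9 3,6-dichloro-4-methoxypyridazine
Conditions: NaOMe (1.0 equiv), MeOH, 0 °C
Reagents that add atoms: sodium methoxide (NaOMe), [Na+].[O-]C
Why: Nucleophilic aromatic substitution; C4, para to N1 and flanked by a chlorine, is the most electrophilic carbon of 8, so one equivalent of methoxide in the cold should give the 4-methoxy compound.

Step 5
Reactants: 7 tert-butyl[3-(7-methoxy-1-benzofuran-5-yl)propoxy]dimethylsilane; 9 3,6-dichloro-4-methoxypyridazine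
Product: 12 6-[5-(3-{[tert-butyl(dimethyl)silyl]oxy}propyl)-7-methoxy-1-benzofuran-2-yl]-3-chloro-4-methoxypyridazine, via 2-lithiobenzofuran 10 (not isolated), via benzofuranylzinc chloride 11 (not isolated)
Conditions: n-BuLi, THF, −78 °C; ZnCl2, −78 → 0 °C; then 9, Pd(PPh3)4 (cat.), rt → 50 °C
Reagents that add atoms: none
Why: Lithiation at C2, the most acidic C–H of the benzofuran, transmetalation to zinc and Negishi coupling. Oxidative addition of zerovalent palladium should occur at C6–Cl of 9, which is meta to the methoxy group, and not at C3–Cl, which the adjacent methoxy donor shields and deactivates; this leaves the chloride that step 12 needs.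

Step 6
Reactants: 13 (R)-2,2-dimethyl-1,3-dioxolane-4-carbaldehyde
Product: 14 (S)-4-ethynyl-2,2-dimethyl-1,3-dioxolane
Conditions: dimethyl (1-diazo-2-oxopropyl)phosphonate, K2CO3, MeOH, 0 °C → rt
Reagents that add atoms: dimethyl (1-diazo-2-oxopropyl)phosphonate, COP(=O)(OC)C(=[N+]=[N-])C(C)=O
Why: Seyferth–Gilbert homologation in its Ohira–Bestmann form turns the aldehyde into the terminal alkyne under mild carbonate conditions; no bond to the stereocentre is made or broken, and the low temperature limits enolisation of the α-alkoxy aldehyde.

Step 7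
Reactants: 14 (S)-4-ethynyl-2,2-dimethyl-1,3-dioxolane
Product: 15 (S)-but-3-yne-1,2-diol
Conditions: Dowex 50WX8 (H+ form), MeOH–H2O, rt
Reagents that add atoms: none
Why: Acid-catalysed acetal hydrolysis; the resin is filtered off, so the water-soluble diol is isolated by evaporation alone.

Step 8
Reactants: 15 (S)-but-3-yne-1,2-diol
Product: 16 (S)-1-{[tri(propan-2-yl)silyl]oxy}but-3-yn-2-ol
Conditions: TIPSCl, imidazole, CH2Cl2, 0 °C
Reagents that add atoms: chlorotri(propan-2-yl)silane (TIPSCl), CC(C)[Si](Cl)(C(C)C)C(C)C
Why: Selective silylation of the primary hydroxyl group of a 1,2-diol by a bulky silyl chloride; triisopropylsilyl is used because it should not migrate to the neighbouring alkoxide in step 12.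

Step 9
Reactants: 16 (S)-1-{[tri(propan-2-yl)silyl]oxy}but-3-yn-2-ol
Product: 17 (S)-1-{[tri(propan-2-yl)silyl]oxy}but-3-yn-2-yl methanesulfonate
Conditions: MsCl, Et3N, CH2Cl2, −20 °C
Reagents that add atoms: methanesulfonyl chloride (MsCl), CS(=O)(=O)Cl
Why: O-Sulfonylation of the secondary propargylic alcohol; the C–O bond is not touched, so the configuration is retained, and the mesylate is used at once.

Step 10
Reactants: 18 vanillin
Product: 19 4-formyl-2-methoxyphenyl 4-methylbenzenesulfonate
Conditions: TsCl, Et3N, DMAP (cat.), CH2Cl2, 0 °C → rt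
Reagents that add atoms: 4-methylbenzenesulfonyl chloride (TsCl), Cc1ccc(cc1)S(=O)(=O)Cl
Why: O-Sulfonylation of the phenol; the tosylate makes ring A electron-poor for steps 11 to 13, cannot fragment through a sulfene under alkoxide conditions because it has no α-hydrogen, and is inert to zerovalent palladium with PPh3.

Step 11
Reactants: 17 (S)-1-{[tri(propan-2-yl)silyl]oxy}but-3-yn-2-yl methanesulfonate; 19 4-formyl-2-methoxyphenyl 4-methylbenzenesulfonate
Product: 21 4-[(1S,2R)-1-hydroxy-2-({[tri(propan-2-yl)silyl]oxy}methyl)but-3-yn-1-yl]-2-methoxyphenyl 4-methylbenzenesulfonate, via allenylzinc 20 (not isolated)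
Conditions: Pd(OAc)2 (cat.), PPh3 (cat.), Et2Zn, THF, −20 °C; aq. NH4Cl
Reagents that add atoms: none
Why: Palladium-catalysed zincation of a propargylic mesylate followed by SE2′ addition of the allenylzinc to an aldehyde: zerovalent palladium displaces the mesylate of 17 in an anti SN2′ sense and transmetalation gives the (P)-allenylzinc 20. Addition through a cyclic transition state on the allene face that carries zinc sets the propargylic carbon as R, and the aryl group turns away from the CH2OSi substituent, which should give the anti (1S) carbinol.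

Step 12
Reactants: 21 4-[(1S,2R)-1-hydroxy-2-({[tri(propan-2-yl)silyl]oxy}methyl)but-3-yn-1-yl]-2-methoxyphenyl 4-methylbenzenesulfonate; 12 6-[5-(3-{[tert-butyl(dimethyl)silyl]oxy}propyl)-7-methoxy-1-benzofuran-2-yl]-3-chloro-4-methoxypyridazine
Product: 23 4-[(1S,2R)-1-({6-[5-(3-{[tert-butyl(dimethyl)silyl]oxy}propyl)-7-methoxy-1-benzofuran-2-yl]-4-methoxypyridazin-3-yl}oxy)-2-({[tri(propan-2-yl)silyl]oxy}methyl)but-3-yn-1-yl]-2-methoxyphenyl 4-methylbenzenesulfonate, via sodium alkoxide 22 (not isolated)
Conditions: NaH, THF–DMF (4:1), 0 °C; then 12, 0 °C → rt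
Reagents that add atoms: none
Why: Nucleophilic aromatic substitution (addition–elimination) of the alkoxide at C3 of 12, the only carbon with a leaving group; the carbinol C–O bond is not broken, so C1 keeps its S configuration.

Step 13
Reactants: 23 4-[(1S,2R)-1-({6-[5-(3-{[tert-butyl(dimethyl)silyl]oxy}propyl)-7-methoxy-1-benzofuran-2-yl]-4-methoxypyridazin-3-yl}oxy)-2-({[tri(propan-2-yl)silyl]oxy}methyl)but-3-yn-1-yl]-2-methoxyphenyl 4-methylbenzenesulfonate
Product: 25 4-[(2S,3R)-5-[5-(3-{[tert-butyl(dimethyl)silyl]oxy}propyl)-7-methoxy-1-benzofuran-2-yl]-7-methoxy-3-({[tri(propan-2-yl)silyl]oxy}methyl)-2,3-dihydro-1-benzofuran-2-yl]-2-methoxyphenyl 4-methylbenzenesulfonate, via diazabicyclooctatriene adduct 24 (not isolated)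
Conditions: 1,3,5-triisopropylbenzene (0.01 M), degassed, sealed vessel, 200–220 °C
Reagents that add atoms: none
Why: Intramolecular inverse-electron-demand Diels–Alder reaction in which C3–C4–C5–C6 of the pyridazine is the electron-poor diene and the tethered terminal alkyne the dienophile: the internal alkyne carbon bonds to pyridazine C3 and the terminal carbon to C6, giving the 2,3-diazabicyclo[2.2.2]octatriene 24, which loses N2 by cycloreversion and leaves ring C aromatic. The closest known reaction type is the thermal cycloaddition–cycloreversion of 3-(alk-3-ynyloxy)pyridazines to 2,3-dihydrobenzofurans. Ring B closes in the cycloaddition itself as a five-membered ring through the three-atom tether O1–C2–C3 (bond C3a–C7a), and ring C is completed by the second new bond C4–C5 and the loss of N2. No stereocentre is formed in the product: the bridgehead centres of 24 disappear on aromatisation and C2 and C3 are spectators, so both faces of the pyridazine lead to the same 25. Regiochemistry is fixed by the tether, which can reach only C3 with the internal alkyne carbon. The selectivity that matters is cycloaddition over heterolysis, O-to-N shift or retro-ene loss of the benzylic pyridazinyl ether; the sulfonate on ring A destabilises a benzylic cation, the two substituents on the tether favour the folded conformer (Thorpe–Ingold effect), and high dilution in a non-polar hydrocarbon disfavours ion pairs and bimolecular paths. The 4-methoxy donor raises the LUMO of the diene, so a higher temperature than for unsubstituted cases is expected.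

Step 14
Reactants: 25 4-[(2S,3R)-5-[5-(3-{[tert-butyl(dimethyl)silyl]oxy}propyl)-7-methoxy-1-benzofuran-2-yl]-7-methoxy-3-({[tri(propan-2-yl)silyl]oxy}methyl)-2,3-dihydro-1-benzofuran-2-yl]-2-methoxyphenyl 4-methylbenzenesulfonate
Product: 26 4-[(2S,3R)-5-[5-(3-{[tert-butyl(dimethyl)silyl]oxy}propyl)-7-methoxy-1-benzofuran-2-yl]-7-methoxy-3-({[tri(propan-2-yl)silyl]oxy}methyl)-2,3-dihydro-1-benzofuran-2-yl]-2-methoxyphenol
Conditions: KOH, MeOH–THF, 60 °C; then aq. HCl to pH 6
Reagents that add atoms: none
Why: Hydroxide attacks sulfur of the aryl sulfonate (S–O cleavage) and releases the phenoxide; the silyl ethers are kept during this step so that the CH2O group at C3 cannot be lost as formaldehyde from the phenoxide.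

Step 15
Reactants: 26 4-[(2S,3R)-5-[5-(3-{[tert-butyl(dimethyl)silyl]oxy}propyl)-7-methoxy-1-benzofuran-2-yl]-7-methoxy-3-({[tri(propan-2-yl)silyl]oxy}methyl)-2,3-dihydro-1-benzofuran-2-yl]-2-methoxyphenol
Product: 27 4-[(2S,3R)-3-(hydroxymethyl)-5-[5-(3-hydroxypropyl)-7-methoxy-1-benzofuran-2-yl]-7-methoxy-2,3-dihydro-1-benzofuran-2-yl]-2-methoxyphenol
Conditions: TBAF, AcOH, THF, rt → 40 °C
Reagents that add atoms: none
Why: Fluoride-mediated cleavage of both silyl ethers; acetic acid buffers the mixture so that the phenol is not held as its phenoxide, and C2 and C3 are not involved.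

## Compound list

1 | 4-(3-hydroxypropyl)-2-methoxyphenol (dihydroconiferyl alcohol) | COc1cc(CCCO)ccc1O | starting material
2 | 4-(3-hydroxypropyl)-2-iodo-6-methoxyphenol | COc1cc(CCCO)cc(I)c1O | intermediate
3 | ethynyltrimethylsilane | C#C[Si](C)(C)C | starting material
4 | 4-(3-hydroxypropyl)-2-methoxy-6-[(trimethylsilyl)ethynyl]phenol | COc1cc(CCCO)cc(C#C[Si](C)(C)C)c1O | intermediate
5 | 2-ethynyl-4-(3-hydroxypropyl)-6-methoxyphenol | COc1cc(CCCO)cc(C#C)c1O | intermediate
6 | 3-(7-methoxy-1-benzofuran-5-yl)propan-1-ol | COc1cc(CCCO)cc2ccoc12 | intermediate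
7 | tert-butyl[3-(7-methoxy-1-benzofuran-5-yl)propoxy]dimethylsilane | COc1cc(CCCO[Si](C)(C)C(C)(C)C)cc2ccoc12 | intermediate
8 | 3,4,6-trichloropyridazine | Clc1cc(Cl)c(Cl)nn1 | starting material
9 | 3,6-dichloro-4-methoxypyridazine | COc1cc(Cl)nnc1Cl | intermediate
10 | [5-(3-{[tert-butyl(dimethyl)silyl]oxy}propyl)-7-methoxy-1-benzofuran-2-yl]lithium | [Li]c1cc2cc(CCCO[Si](C)(C)C(C)(C)C)cc(OC)c2o1 | intermediate
11 | chloro[5-(3-{[tert-butyl(dimethyl)silyl]oxy}propyl)-7-methoxy-1-benzofuran-2-yl]zinc | Cl[Zn]c1cc2cc(CCCO[Si](C)(C)C(C)(C)C)cc(OC)c2o1 | intermediate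
12 | 6-[5-(3-{[tert-butyl(dimethyl)silyl]oxy}propyl)-7-methoxy-1-benzofuran-2-yl]-3-chloro-4-methoxypyridazine | COc1cc(-c2cc3cc(CCCO[Si](C)(C)C(C)(C)C)cc(OC)c3o2)nnc1Cl | intermediate
13 | (R)-2,2-dimethyl-1,3-dioxolane-4-carbaldehyde | O=C[C@H]1COC(C)(C)O1 | starting material
14 | (S)-4-ethynyl-2,2-dimethyl-1,3-dioxolane | C#C[C@H]1COC(C)(C)O1 | intermediate
15 | (S)-but-3-yne-1,2-diol | C#C[C@H](O)CO | intermediate
16 | (S)-1-{[tri(propan-2-yl)silyl]oxy}but-3-yn-2-ol | C#C[C@H](O)CO[Si](C(C)C)(C(C)C)C(C)C | intermediate
17 | (S)-1-{[tri(propan-2-yl)silyl]oxy}but-3-yn-2-yl methanesulfonate | C#C[C@H](OS(C)(=O)=O)CO[Si](C(C)C)(C(C)C)C(C)C | intermediate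
18 | vanillin (4-hydroxy-3-methoxybenzaldehyde) | COc1cc(C=O)ccc1O | starting material
19 | 4-formyl-2-methoxyphenyl 4-methylbenzenesulfonate | COc1cc(C=O)ccc1OS(=O)(=O)c1ccc(C)cc1 | intermediate
20 | ethyl[(P)-4-{[tri(propan-2-yl)silyl]oxy}buta-1,2-dien-1-yl]zinc | CC[Zn]C([H])=[C@@]=C([H])CO[Si](C(C)C)(C(C)C)C(C)C | intermediate
21 | 4-[(1S,2R)-1-hydroxy-2-({[tri(propan-2-yl)silyl]oxy}methyl)but-3-yn-1-yl]-2-methoxyphenyl 4-methylbenzenesulfonate | COc1cc([C@@H](O)[C@@H](CO[Si](C(C)C)(C(C)C)C(C)C)C#C)ccc1OS(=O)(=O)c1ccc(C)cc1 | intermediate
22 | sodium (1S,2R)-1-{3-methoxy-4-[(4-methylbenzenesulfonyl)oxy]phenyl}-2-({[tri(propan-2-yl)silyl]oxy}methyl)but-3-yn-1-olate | COc1cc([C@@H]([O-])[C@@H](CO[Si](C(C)C)(C(C)C)C(C)C)C#C)ccc1OS(=O)(=O)c1ccc(C)cc1.[Na+] | intermediate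
23 | 4-[(1S,2R)-1-({6-[5-(3-{[tert-butyl(dimethyl)silyl]oxy}propyl)-7-methoxy-1-benzofuran-2-yl]-4-methoxypyridazin-3-yl}oxy)-2-({[tri(propan-2-yl)silyl]oxy}methyl)but-3-yn-1-yl]-2-methoxyphenyl 4-methylbenzenesulfonate | COc1cc([C@@H](Oc2nnc(-c3cc4cc(CCCO[Si](C)(C)C(C)(C)C)cc(OC)c4o3)cc2OC)[C@@H](CO[Si](C(C)C)(C(C)C)C(C)C)C#C)ccc1OS(=O)(=O)c1ccc(C)cc1 | intermediate
24 | 2,3-diazabicyclo[2.2.2]octa-2,5,7-triene cycloadduct of 23 (bridgeheads: former pyridazine C3 bearing O1 and former C6 bearing the benzofuranyl group; dihydrofuran ring already closed; bridgehead configuration left open, both forms give 25) | COc1cc([C@H]2OC34N=NC(c5cc6cc(CCCO[Si](C)(C)C(C)(C)C)cc(OC)c6o5)(C=C3OC)C=C4[C@@H]2CO[Si](C(C)C)(C(C)C)C(C)C)ccc1OS(=O)(=O)c1ccc(C)cc1 | intermediate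
25 | 4-[(2S,3R)-5-[5-(3-{[tert-butyl(dimethyl)silyl]oxy}propyl)-7-methoxy-1-benzofuran-2-yl]-7-methoxy-3-({[tri(propan-2-yl)silyl]oxy}methyl)-2,3-dihydro-1-benzofuran-2-yl]-2-methoxyphenyl 4-methylbenzenesulfonate | COc1cc([C@H]2Oc3c(OC)cc(-c4cc5cc(CCCO[Si](C)(C)C(C)(C)C)cc(OC)c5o4)cc3[C@@H]2CO[Si](C(C)C)(C(C)C)C(C)C)ccc1OS(=O)(=O)c1ccc(C)cc1 | intermediate
26 | 4-[(2S,3R)-5-[5-(3-{[tert-butyl(dimethyl)silyl]oxy}propyl)-7-methoxy-1-benzofuran-2-yl]-7-methoxy-3-({[tri(propan-2-yl)silyl]oxy}methyl)-2,3-dihydro-1-benzofuran-2-yl]-2-methoxyphenol | COc1cc([C@H]2Oc3c(OC)cc(-c4cc5cc(CCCO[Si](C)(C)C(C)(C)C)cc(OC)c5o4)cc3[C@@H]2CO[Si](C(C)C)(C(C)C)C(C)C)ccc1O | intermediate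
27 | 4-[(2S,3R)-3-(hydroxymethyl)-5-[5-(3-hydroxypropyl)-7-methoxy-1-benzofuran-2-yl]-7-methoxy-2,3-dihydro-1-benzofuran-2-yl]-2-methoxyphenol | COc1cc([C@H]2Oc3c(OC)cc(-c4cc5cc(CCCO)cc(OC)c5o4)cc3[C@@H]2CO)ccc1O | target

## Step count and least certain steps

Total: 15 steps. Longest linear sequence: 9 steps (steps 6, 7, 8, 9, 11, 12, 13, 14 and 15, from 13).

**Step 13 (key step).** Heterolysis of the benzylic C–O bond, followed by O-to-N shift of the benzylic group or elimination, or retro-ene loss of the pyridazinyl group, may outrun a cycloaddition that is slowed by the methoxy donor on the diene and by the conjugated benzofuranyl group on the reacting C6. The fallback keeps the same cycloaddition but runs it on a pyridazine with no substituent at C6 and makes the biaryl bond afterwards. It sets out from alkoxide 22 and comes back at 25. 22 is treated with 3-chloro-4-methoxypyridazine (THF–DMF, 0 °C → rt) to give the 4-methoxypyridazin-3-yl ether of 21 F1. Heating as in step 13 should give the 5-unsubstituted 7-methoxy-2,3-dihydrobenzofuran F2. Bromination with N-bromosuccinimide in MeCN at 0 °C should go para to O1, at C5, since ring A is deactivated by its sulfonate, to give the 5-bromo compound F3. Negishi coupling of F3 with zinc reagent 11 (Pd(OAc)2, SPhos, THF, 50 °C) then gives 25.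

**Step 11.** Facial discrimination of the aromatic aldehyde in the cyclic transition state may be incomplete, giving some syn adduct that is epimeric at the carbinol carbon; partial loss of configuration of the allenylmetal and ethyl transfer from Et2Zn are lesser concerns. The fallback changes control at C2 from kinetic to thermodynamic. It sets out from 21 as a mixture and comes back at 26. Because the minor adduct differs only at the carbon that becomes C2, the mixture of 21 and the (1R,2R) epimer of 21 F4 is carried through steps 12 to 14, which gives the (1R,2R) pyridazinyl ether F5, the (2R,3R) cis-dihydrobenzofuran tosylate F6 and the (2R,3R) cis-phenol F7 alongside 23, 25 and 26. The mixture of 26 and F7 is then treated with a catalytic amount of CF3CO2H in CH2Cl2 at 0 °C. Reversible opening of the C2–O1 bond, assisted by the para-hydroxyl group, should convert F7 into the more stable trans isomer, which is 26 itself because C3 is the same in both.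

**Step 12.** Substitution at a chloride that is deactivated and shielded by the neighbouring methoxy group may be slow, which leaves time for silyl migration, deprotonation of the alkyne or fragmentation of the alkoxide. The fallback changes the leaving group. It sets out from 12 and comes back at 23. 12 is treated with NaSMe (DMF, rt) to give the 3-(methylsulfanyl)pyridazine F8, and oxidation with mCPBA (CH2Cl2, 0 °C) gives the 3-(methylsulfonyl)pyridazine F9. The sulfone should be displaced by alkoxide 22 at −40 °C, a temperature at which the side reactions are slow, to give 23.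

**Step 5.** Site selectivity in the oxidative addition may be lost, giving coupling at C3–Cl or double coupling. The fallback uses a pyridazine with a single halogen and installs the C3 chloride afterwards. It sets out from 7 and comes back at 12. 4-Bromo-6-chloropyridazin-3-amine is heated with NaOMe in MeOH to give 6-chloro-4-methoxypyridazin-3-amine F10. 7 is lithiated as in step 5 and quenched with 2-isopropoxy-4,4,5,5-tetramethyl-1,3,2-dioxaborolane to give the benzofuran-2-yl pinacol boronate F11. Suzuki–Miyaura coupling of F10 and F11 (PdCl2(dppf), K3PO4, dioxane–H2O, 80 °C) gives the 6-(benzofuran-2-yl)-4-methoxypyridazin-3-amine F12, and a Sandmeyer chlorination (tert-butyl nitrite, CuCl2, MeCN, 60 °C) converts F12 into 12.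

## Further compounds

F1 | step 13 | 4-[(1S,2R)-1-[(4-methoxypyridazin-3-yl)oxy]-2-({[tri(propan-2-yl)silyl]oxy}methyl)but-3-yn-1-yl]-2-methoxyphenyl 4-methylbenzenesulfonate | COc1cc([C@@H](Oc2nnccc2OC)[C@@H](CO[Si](C(C)C)(C(C)C)C(C)C)C#C)ccc1OS(=O)(=O)c1ccc(C)cc1
F2 | step 13 | 4-[(2S,3R)-7-methoxy-3-({[tri(propan-2-yl)silyl]oxy}methyl)-2,3-dihydro-1-benzofuran-2-yl]-2-methoxyphenyl 4-methylbenzenesulfonate | COc1cc([C@H]2Oc3c(OC)cccc3[C@@H]2CO[Si](C(C)C)(C(C)C)C(C)C)ccc1OS(=O)(=O)c1ccc(C)cc1
F3 | step 13 | 4-[(2S,3R)-5-bromo-7-methoxy-3-({[tri(propan-2-yl)silyl]oxy}methyl)-2,3-dihydro-1-benzofuran-2-yl]-2-methoxyphenyl 4-methylbenzenesulfonate | COc1cc([C@H]2Oc3c(OC)cc(Br)cc3[C@@H]2CO[Si](C(C)C)(C(C)C)C(C)C)ccc1OS(=O)(=O)c1ccc(C)cc1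
F4 | step 11 | 4-[(1R,2R)-1-hydroxy-2-({[tri(propan-2-yl)silyl]oxy}methyl)but-3-yn-1-yl]-2-methoxyphenyl 4-methylbenzenesulfonate | COc1cc([C@H](O)[C@@H](CO[Si](C(C)C)(C(C)C)C(C)C)C#C)ccc1OS(=O)(=O)c1ccc(C)cc1
F5 | step 11 | 4-[(1R,2R)-1-({6-[5-(3-{[tert-butyl(dimethyl)silyl]oxy}propyl)-7-methoxy-1-benzofuran-2-yl]-4-methoxypyridazin-3-yl}oxy)-2-({[tri(propan-2-yl)silyl]oxy}methyl)but-3-yn-1-yl]-2-methoxyphenyl 4-methylbenzenesulfonate | COc1cc([C@H](Oc2nnc(-c3cc4cc(CCCO[Si](C)(C)C(C)(C)C)cc(OC)c4o3)cc2OC)[C@@H](CO[Si](C(C)C)(C(C)C)C(C)C)C#C)ccc1OS(=O)(=O)c1ccc(C)cc1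
F6 | step 11 | 4-[(2R,3R)-5-[5-(3-{[tert-butyl(dimethyl)silyl]oxy}propyl)-7-methoxy-1-benzofuran-2-yl]-7-methoxy-3-({[tri(propan-2-yl)silyl]oxy}methyl)-2,3-dihydro-1-benzofuran-2-yl]-2-methoxyphenyl 4-methylbenzenesulfonate | COc1cc([C@@H]2Oc3c(OC)cc(-c4cc5cc(CCCO[Si](C)(C)C(C)(C)C)cc(OC)c5o4)cc3[C@@H]2CO[Si](C(C)C)(C(C)C)C(C)C)ccc1OS(=O)(=O)c1ccc(C)cc1
F7 | step 11 | 4-[(2R,3R)-5-[5-(3-{[tert-butyl(dimethyl)silyl]oxy}propyl)-7-methoxy-1-benzofuran-2-yl]-7-methoxy-3-({[tri(propan-2-yl)silyl]oxy}methyl)-2,3-dihydro-1-benzofuran-2-yl]-2-methoxyphenol | COc1cc([C@@H]2Oc3c(OC)cc(-c4cc5cc(CCCO[Si](C)(C)C(C)(C)C)cc(OC)c5o4)cc3[C@@H]2CO[Si](C(C)C)(C(C)C)C(C)C)ccc1O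
F8 | step 12 | 6-[5-(3-{[tert-butyl(dimethyl)silyl]oxy}propyl)-7-methoxy-1-benzofuran-2-yl]-4-methoxy-3-(methylsulfanyl)pyridazine | COc1cc(-c2cc3cc(CCCO[Si](C)(C)C(C)(C)C)cc(OC)c3o2)nnc1SC
F9 | step 12 | 6-[5-(3-{[tert-butyl(dimethyl)silyl]oxy}propyl)-7-methoxy-1-benzofuran-2-yl]-4-methoxy-3-(methylsulfonyl)pyridazine | COc1cc(-c2cc3cc(CCCO[Si](C)(C)C(C)(C)C)cc(OC)c3o2)nnc1S(C)(=O)=O
F10 | step 5 | 6-chloro-4-methoxypyridazin-3-amine | COc1cc(Cl)nnc1N
F11 | step 5 | tert-butyl{3-[7-methoxy-2-(4,4,5,5-tetramethyl-1,3,2-dioxaborolan-2-yl)-1-benzofuran-5-yl]propoxy}dimethylsilane | COc1cc(CCCO[Si](C)(C)C(C)(C)C)cc2cc(B3OC(C)(C)C(C)(C)O3)oc12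
F12 | step 5 | 6-[5-(3-{[tert-butyl(dimethyl)silyl]oxy}propyl)-7-methoxy-1-benzofuran-2-yl]-4-methoxypyridazin-3-amine | COc1cc(-c2cc3cc(CCCO[Si](C)(C)C(C)(C)C)cc(OC)c3o2)nnc1N
A1 | alternative 1 | 4-bromo-2-{2-[(tert-butyldimethylsilyl)oxy]-1-(phenylsulfonyl)ethyl}-6-methoxyphenol (racemic) | COc1cc(Br)cc(C(CO[Si](C)(C)C(C)(C)C)S(=O)(=O)c2ccccc2)c1O
A2 | alternative 1 | 1-[4-(benzyloxy)-3-methoxybenzyl]-trans-2,5-dimethylthiolan-1-ium tetrafluoroborate (one enantiomer; the SMILES omits the configuration of the thiolane) | CC1CCC(C)[S+]1Cc1ccc(OCc2ccccc2)c(OC)c1.F[B-](F)(F)F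
A3 | alternative 1 | tert-butyl{[(2S,3R)-2-(4-benzyloxy-3-methoxyphenyl)-5-bromo-7-methoxy-2,3-dihydro-1-benzofuran-3-yl]methoxy}dimethylsilane | COc1cc([C@H]2Oc3c(OC)cc(Br)cc3[C@@H]2CO[Si](C)(C)C(C)(C)C)ccc1OCc1ccccc1
A4 | alternative 2 | methyl 2-{2-[(4-benzyloxy-3-methoxybenzyl)oxy]-5-bromo-3-methoxyphenyl}-2-diazoacetate | COC(=O)C(=[N+]=[N-])c1cc(Br)cc(OC)c1OCc1ccc(OCc2ccccc2)c(OC)c1
A5 | alternative 2 | methyl (2S,3S)-2-(4-benzyloxy-3-methoxyphenyl)-5-bromo-7-methoxy-2,3-dihydro-1-benzofuran-3-carboxylate (trans) | COc1cc([C@H]2Oc3c(OC)cc(Br)cc3[C@@H]2C(=O)OC)ccc1OCc1ccccc1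
A6 | alternative 3 | (2S,3R)-3-(acetoxymethyl)-2-(4-acetoxy-3-methoxyphenyl)-7-methoxy-2,3-dihydro-1-benzofuran-5-carbonyl chloride | COc1cc([C@H]2Oc3c(OC)cc(C(=O)Cl)cc3[C@@H]2COC(C)=O)ccc1OC(C)=O
A7 | alternative 3 | [5-(3-acetoxypropyl)-2-hydroxy-3-methoxybenzyl]triphenylphosphonium bromide | COc1cc(CCCOC(C)=O)cc(C[P+](c2ccccc2)(c2ccccc2)c2ccccc2)c1O.[Br-]
A8 | alternative 3 | triacetate of 27: 4-[(2S,3R)-3-(acetoxymethyl)-5-[5-(3-acetoxypropyl)-7-methoxy-1-benzofuran-2-yl]-7-methoxy-2,3-dihydro-1-benzofuran-2-yl]-2-methoxyphenyl acetate | COc1cc([C@H]2Oc3c(OC)cc(-c4cc5cc(CCCOC(C)=O)cc(OC)c5o4)cc3[C@@H]2COC(C)=O)ccc1OC(C)=O
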